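Numbering: tetralin C1 (CHOH), C2, C3, C4 (CH bearing the naphthyl), C4a, C5 (OMe) to C8, C8a. Ring A is the anisole ring, ring B the saturated ring, and the naphthyl atoms are primed.
Enabling feature: C1 and C4 are both benzylic, sit on the adjacent ring A carbons C8a and C4a, and carry O and C1' on the same face of ring B. A suprafacial [4+2] addition leaves exactly this pattern when a ring A o-quinodimethane has both terminal substituents pointing outward.
Cuts: a carboxyl is put back on C2, then C1–C2 and C3–C4 are cut together to give tert-butyl acrylate and a 2-(naphthylmethyl)-3-methoxybenzaldehyde. The CH2–C1' bond is cut next, giving a benzylic bromide and a 4-bromo-1-naphthol ether.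
Forward order: ring A and the naphthalene are bought and joined through CH2 by Negishi coupling, and the ester is taken to the aldehyde. Ring B, the only ring made, closes in the light-driven cycloaddition; the C2 carboxyl is then excised by Barton decarboxylation and both silyl ethers fall in one last step.
Stereochemistry: the cis C1/C4 relation comes from the diene geometry and the suprafacial addition, and the absolute (1S,4S) sense from (TADDOLate)Ti(OiPr)2. The third centre (C2) is transient.

Key step: step 9

Assumption: the route is written for the TADDOLate enantiomer that leaves open the diene face leading to (1S,4S); both enantiomers of the ligand are equally available.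

Step 1
Reactants: 1 naphthalene-1,8-diol
Product: 2 8-methoxynaphthalen-1-ol
Conditions: MeI (1.05 equiv), K2CO3 (1.1 equiv), acetone, reflux
Reagents that add atoms: iodomethane, CI
Why: Williamson O-methylation should stop at the monoether because the remaining hydroxyl is locked in a peri hydrogen bond to the new methoxy oxygen and is deprotonated far less readily.

Step 2
Reactants: 2 8-methoxynaphthalen-1-ol
Product: 3 4-bromo-8-methoxynaphthalen-1-ol
Conditions: NBS (1.0 equiv), MeCN, −20 → 0 °C, dark
Reagents that add atoms: N-bromosuccinimide, O=C1CCC(=O)N1Br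
Why: Electrophilic aromatic bromination goes to the phenol ring, the more activated of the two, and NBS in polar MeCN is known to favour the para position C4 over the ortho position C2 in 1-naphthols.

Step 3
Reactants: 3 4-bromo-8-methoxynaphthalen-1-ol
Product: 4 (4-bromo-8-methoxynaphthalen-1-yl)oxytriisopropylsilane
Conditions: TIPSOTf (1.2 equiv), 2,6-lutidine (1.5 equiv), CH2Cl2, 0 → 25 °C
Reagents that add atoms: triisopropylsilyl trifluoromethanesulfonate, CC(C)[Si](OS(=O)(=O)C(F)(F)F)(C(C)C)C(C)C
Why: Silyl ether formation with the triflate overcomes the hydrogen-bonded, peri-hindered hydroxyl, and the aryl TIPS ether withstands organozinc, hydride, titanium alkoxide and radical conditions yet falls to fluoride together with the later C1 silyl ether.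

Step 4
Reactants: 5 3-methoxy-2-methylbenzoic acid
Product: 6 methyl 3-methoxy-2-methylbenzoate
Conditions: MeOH, H2SO4 (cat.), reflux
Reagents that add atoms: methanol, CO
Why: Fischer esterification in excess methanol is routine for a mono-ortho-substituted benzoic acid.

Step 5
Reactants: 6 methyl 3-methoxy-2-methylbenzoate
Product: 7 methyl 2-(bromomethyl)-3-methoxybenzoate
Conditions: NBS (1.05 equiv), AIBN (5 mol %), PhCF3, 85 °C
Reagents that add atoms: N-bromosuccinimide, O=C1CCC(=O)N1Br
Why: Wohl–Ziegler radical bromination attacks the only benzylic C–H bonds, while the non-polar medium and the ester-deactivated ring hold back ionic ring bromination.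

Step 6
Reactants: 7 methyl 2-(bromomethyl)-3-methoxybenzoate; 4 (4-bromo-8-methoxynaphthalen-1-yl)oxytriisopropylsilane
Product: 9 methyl 3-methoxy-2-{[5-methoxy-4-(triisopropylsilyloxy)naphthalen-1-yl]methyl}benzoate, via benzylic zinc bromide 8 (not isolated)
Conditions: Zn dust (1.5 equiv), LiCl (1.5 equiv), THF, 0 → 25 °C; then 4, Pd(OAc)2 (2 mol %), SPhos (4 mol %), THF, 25 → 50 °C
Reagents that add atoms: none
Why: In this Negishi coupling, LiCl-assisted zinc insertion gives an ester-tolerant benzylic zinc reagent, and the electron-rich biaryl phosphine lets zerovalent palladium insert into the electron-rich, peri-hindered C–Br bond of 4 so that the CH2–C1' bond forms under mild conditions.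

Step 7
Reactants: 9 methyl 3-methoxy-2-{[5-methoxy-4-(triisopropylsilyloxy)naphthalen-1-yl]methyl}benzoate
Product: 10 (3-methoxy-2-{[5-methoxy-4-(triisopropylsilyloxy)naphthalen-1-yl]methyl}phenyl)methanol
Conditions: iBu2AlH (2.5 equiv), CH2Cl2, −78 → 0 °C; aq. potassium sodium tartrate
Reagents that add atoms: none
Why: Hydride reduction takes the aryl ester fully to the benzylic alcohol, and the methyl and silyl ethers are inert to iBu2AlH at low temperature.

Step 8
Reactants: 10 (3-methoxy-2-{[5-methoxy-4-(triisopropylsilyloxy)naphthalen-1-yl]methyl}phenyl)methanol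
Product: 11 3-methoxy-2-{[5-methoxy-4-(triisopropylsilyloxy)naphthalen-1-yl]methyl}benzaldehyde
Conditions: MnO2 (activated, excess), CH2Cl2, 25 °C
Reagents that add atoms: none
Why: Heterogeneous MnO2 oxidation is selective for benzylic alcohols, stops at the aldehyde and leaves the electron-rich naphthalene and the diarylmethane CH2 untouched.

Step 9
Reactants: 11 3-methoxy-2-{[5-methoxy-4-(triisopropylsilyloxy)naphthalen-1-yl]methyl}benzaldehyde; 12 tert-butyl acrylate
Product: 14 tert-butyl (1S,2S,4S)-1-hydroxy-5-methoxy-4-[5-methoxy-4-(triisopropylsilyloxy)naphthalen-1-yl]-1,2,3,4-tetrahydronaphthalene-2-carboxylate, via outward-outward hydroxy-o-quinodimethane 13 (not isolated)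
Conditions: Ti(OiPr)4 (1.5 equiv), TADDOL (1.6 equiv, whichever enantiomer leads to the 1S,4S series), toluene, 25 °C, iPrOH removed in vacuo; then 11, 12 (5 equiv), toluene, argon, 365 nm LED, 0–10 °C; aq. NaHCO3
Reagents that add atoms: none
Why: Light of 365 nm, which the dialkoxynaphthalene hardly absorbs, excites the aldehyde, whose oxygen takes a hydrogen from the doubly benzylic CH2 in a 1,5-shift; the biradical relaxes to dienol 13, and exchange of its outward hydroxyl for an isopropoxide on tetravalent titanium holds it as a long-lived dienolate. The closest known reaction type is the Ti(OiPr)4/TADDOL-mediated enantioselective photoenolization/Diels–Alder reaction of 2-alkylbenzaldehydes with α,β-unsaturated carbonyl compounds, and dienols from 2-benzylbenzaldehydes are known to be trapped by acrylic and fumaric esters. Ring B closes as a six-membered carbocycle by a concerted suprafacial [4+2] cycloaddition that forms C1–C2 and C3–C4 together, the oxygen donor at C1 placing the largest diene coefficient on C4 so that the acrylate CH2 bonds there and the ester lands on C2. C1 and C4 come out cis because hydroxyl and naphthyl both stand outward on the diene: an inward naphthyl would collide with the inward hydrogen of the hydroxymethylene terminus, whereas the outward naphthyl escapes the C5 methoxy group by turning perpendicular to the diene plane. C2 is set cis to C1 by the endo approach enforced when the same titanium centre binds the dienolate oxygen and the ester carbonyl, and the absolute configuration follows from the aryl groups of the TADDOLate ligand, which leave one diene face open. The step needs only face selectivity and diene geometry, since C2 later becomes CH2 and an exo adduct would converge on 18; the tert-butyl ester is chosen because it does not exchange with titanium isopropoxide and can later be removed without base.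

Step 10
Reactants: 14 tert-butyl (1S,2S,4S)-1-hydroxy-5-methoxy-4-[5-methoxy-4-(triisopropylsilyloxy)naphthalen-1-yl]-1,2,3,4-tetrahydronaphthalene-2-carboxylate
Product: 16 (1S,2S,4S)-1-(tert-butyldimethylsilyloxy)-5-methoxy-4-[5-methoxy-4-(triisopropylsilyloxy)naphthalen-1-yl]-1,2,3,4-tetrahydronaphthalene-2-carboxylic acid, via bis-silylated silyl ester 15 (not isolated)
Conditions: TBSOTf (4 equiv), 2,6-lutidine (6 equiv), CH2Cl2, 0 → 25 °C; then AcOH/THF/H2O, 25 °C
Reagents that add atoms: tert-butyldimethylsilyl trifluoromethanesulfonate, CC(C)(C)[Si](C)(C)OS(=O)(=O)C(F)(F)F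
Why: The silyl triflate with a hindered pyridine base silylates the C1 hydroxyl and turns the tert-butyl ester into a silyl ester with loss of isobutene (a known non-basic tert-butyl ester cleavage of β-hydroxy esters), and only the much more labile silyl ester is then hydrolysed by dilute acetic acid, so the C2–H never meets base and β-elimination of the C1 oxygen is avoided.

Step 11
Reactants: 16 (1S,2S,4S)-1-(tert-butyldimethylsilyloxy)-5-methoxy-4-[5-methoxy-4-(triisopropylsilyloxy)naphthalen-1-yl]-1,2,3,4-tetrahydronaphthalene-2-carboxylic acid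
Product: 18 tert-butyl({(1S,4S)-5-methoxy-4-[5-methoxy-4-(triisopropylsilyloxy)naphthalen-1-yl]-1,2,3,4-tetrahydronaphthalen-1-yl}oxy)dimethylsilane, via Barton ester 17 (not isolated)
Conditions: 1-hydroxypyridine-2(1H)-thione (1.2 equiv), DCC (1.2 equiv), DMAP (cat.), CH2Cl2, 0 → 25 °C, dark; then t-BuSH (10 equiv), tungsten lamp, 15 °C
Reagents that add atoms: none
Why: In this Barton reductive decarboxylation, carbodiimide coupling gives the O-acyl thiohydroxamate, visible light starts the radical chain, CO2 is lost and the secondary C2 radical takes hydrogen from the thiol, while C1 and C4 are not part of the radical centre and keep their configuration.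

Step 12
Reactants: 18 tert-butyl({(1S,4S)-5-methoxy-4-[5-methoxy-4-(triisopropylsilyloxy)naphthalen-1-yl]-1,2,3,4-tetrahydronaphthalen-1-yl}oxy)dimethylsilane
Product: 19 (1S,4S)-4-(4-hydroxy-5-methoxynaphthalen-1-yl)-5-methoxy-1,2,3,4-tetrahydronaphthalen-1-ol
Conditions: Bu4NF (3 equiv), AcOH (3 equiv), THF, argon, 0 → 40 °C
Reagents that add atoms: none
Why: Fluoride-induced desilylation cleaves both Si–O bonds at once, and the acetic acid buffer keeps the electron-rich naphtholate from air oxidation while the near-neutral medium does not ionise the benzylic alcohol, so neither stereocentre is touched.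

Compound list
1 | naphthalene-1,8-diol | Oc1cccc2cccc(O)c12 | starting material
2 | 8-methoxynaphthalen-1-ol | COc1cccc2cccc(O)c12 | intermediate
3 | 4-bromo-8-methoxynaphthalen-1-ol | COc1cccc2c(Br)ccc(O)c12 | intermediate
4 | (4-bromo-8-methoxynaphthalen-1-yl)oxytriisopropylsilane | COc1cccc2c(Br)ccc(O[Si](C(C)C)(C(C)C)C(C)C)c12 | intermediate
5 | 3-methoxy-2-methylbenzoic acid | COc1cccc(C(=O)O)c1C | starting material
6 | methyl 3-methoxy-2-methylbenzoate | COC(=O)c1cccc(OC)c1C | intermediate
7 | methyl 2-(bromomethyl)-3-methoxybenzoate | COC(=O)c1cccc(OC)c1CBr | intermediate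
8 | [2-methoxy-6-(methoxycarbonyl)benzyl]zinc bromide | COC(=O)c1cccc(OC)c1C[Zn]Br | intermediate
9 | methyl 3-methoxy-2-{[5-methoxy-4-(triisopropylsilyloxy)naphthalen-1-yl]methyl}benzoate | COC(=O)c1cccc(OC)c1Cc1ccc(O[Si](C(C)C)(C(C)C)C(C)C)c2c(OC)cccc12 | intermediate
10 | (3-methoxy-2-{[5-methoxy-4-(triisopropylsilyloxy)naphthalen-1-yl]methyl}phenyl)methanol | OCc1cccc(OC)c1Cc1ccc(O[Si](C(C)C)(C(C)C)C(C)C)c2c(OC)cccc12 | intermediate
11 | 3-methoxy-2-{[5-methoxy-4-(triisopropylsilyloxy)naphthalen-1-yl]methyl}benzaldehyde | O=Cc1cccc(OC)c1Cc1ccc(O[Si](C(C)C)(C(C)C)C(C)C)c2c(OC)cccc12 | intermediate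
12 | tert-butyl acrylate | C=CC(=O)OC(C)(C)C | starting material
13 | hydroxy-o-quinodimethane tautomer of 11, hydroxyl and naphthyl both outward (trans to the other exocyclic carbon), held on titanium through its oxygen in the flask | O/C=C1/C(=C/c2ccc(O[Si](C(C)C)(C(C)C)C(C)C)c3c(OC)cccc23)C(OC)=CC=C1 | intermediate
14 | tert-butyl (1S,2S,4S)-1-hydroxy-5-methoxy-4-[5-methoxy-4-(triisopropylsilyloxy)naphthalen-1-yl]-1,2,3,4-tetrahydronaphthalene-2-carboxylate (all-cis) | COc1cccc2c1[C@H](c1ccc(O[Si](C(C)C)(C(C)C)C(C)C)c3c(OC)cccc13)C[C@H](C(=O)OC(C)(C)C)[C@@H]2O | intermediate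
15 | tert-butyldimethylsilyl (1S,2S,4S)-1-(tert-butyldimethylsilyloxy)-5-methoxy-4-[5-methoxy-4-(triisopropylsilyloxy)naphthalen-1-yl]-1,2,3,4-tetrahydronaphthalene-2-carboxylate | COc1cccc2c1[C@H](c1ccc(O[Si](C(C)C)(C(C)C)C(C)C)c3c(OC)cccc13)C[C@H](C(=O)O[Si](C)(C)C(C)(C)C)[C@@H]2O[Si](C)(C)C(C)(C)C | intermediate
16 | (1S,2S,4S)-1-(tert-butyldimethylsilyloxy)-5-methoxy-4-[5-methoxy-4-(triisopropylsilyloxy)naphthalen-1-yl]-1,2,3,4-tetrahydronaphthalene-2-carboxylic acid | COc1cccc2c1[C@H](c1ccc(O[Si](C(C)C)(C(C)C)C(C)C)c3c(OC)cccc13)C[C@H](C(=O)O)[C@@H]2O[Si](C)(C)C(C)(C)C | intermediate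
17 | 2-thioxopyridin-1(2H)-yl (1S,2S,4S)-1-(tert-butyldimethylsilyloxy)-5-methoxy-4-[5-methoxy-4-(triisopropylsilyloxy)naphthalen-1-yl]-1,2,3,4-tetrahydronaphthalene-2-carboxylate | COc1cccc2c1[C@H](c1ccc(O[Si](C(C)C)(C(C)C)C(C)C)c3c(OC)cccc13)C[C@H](C(=O)On1ccccc1=S)[C@@H]2O[Si](C)(C)C(C)(C)C | intermediate
18 | tert-butyl({(1S,4S)-5-methoxy-4-[5-methoxy-4-(triisopropylsilyloxy)naphthalen-1-yl]-1,2,3,4-tetrahydronaphthalen-1-yl}oxy)dimethylsilane (cis) | COc1cccc2c1[C@H](c1ccc(O[Si](C(C)C)(C(C)C)C(C)C)c3c(OC)cccc13)CC[C@@H]2O[Si](C)(C)C(C)(C)C | intermediate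
19 | (1S,4S)-4-(4-hydroxy-5-methoxynaphthalen-1-yl)-5-methoxy-1,2,3,4-tetrahydronaphthalen-1-ol (cis) | COc1cccc2c1[C@H](c1ccc(O)c3c(OC)cccc13)CC[C@@H]2O | target

Total step count: 12
Longest linear sequence: 10 steps (1, 2, 3, 6, 7, 8, 9, 10, 11, 12)

Steps most likely to fail

Step 9.
- **Energy transfer:** the excited aldehyde may pass its triplet energy to the neighbouring dialkoxynaphthalene, whose triplet lies lower, faster than it abstracts hydrogen. Dienol formation would then become inefficient.
- **Diene geometry:** crowding by the C5 methoxy group may erode the outward geometry at the naphthyl terminus.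
- **Facial control:** a monodentate acrylate may be held too loosely on titanium for good facial selectivity.

The fallback needs no light and moves the stereocontrol to a ketone reduction. It sets out from ester 9 and acrylate 12.
- Deprotonation of the doubly benzylic CH2 of 9 with LiN(iPr)2 (THF, −78 °C) and addition of 12 forms the same C3–C4 and C1–C2 bonds by a Michael–Dieckmann annulation. This gives racemic tert-butyl 5-methoxy-4-[5-methoxy-4-(triisopropylsilyloxy)naphthalen-1-yl]-1-oxo-1,2,3,4-tetrahydronaphthalene-2-carboxylate F1.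
- CF3CO2H in CH2Cl2 followed by warming in toluene removes the ester group and leaves racemic 5-methoxy-4-[5-methoxy-4-(triisopropylsilyloxy)naphthalen-1-yl]-3,4-dihydronaphthalen-1(2H)-one F2.
- Corey–Bakshi–Shibata reduction with (R)-2-methyl-CBS-oxazaborolidine and BH3·SMe2 (THF, −20 °C) should deliver hydride to the same carbonyl face of both antipodes. The (4S)-ketone then gives the cis alcohol (1S,4S)-5-methoxy-4-[5-methoxy-4-(triisopropylsilyloxy)naphthalen-1-yl]-1,2,3,4-tetrahydronaphthalen-1-ol F3.
- The (4R)-ketone gives the trans alcohol (1S,4R)-5-methoxy-4-[5-methoxy-4-(triisopropylsilyloxy)naphthalen-1-yl]-1,2,3,4-tetrahydronaphthalen-1-ol F4. The two are diastereomers and are separated on silica, so at most half of the material can follow the productive branch.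
- F3 is desilylated under the conditions of step 12 and comes back to the route at 19.

Step 2.
- **Ortho attack:** the peri hydrogen bond may weaken the solvent effect that steers bromine to C4, so attack at C2 may compete.
- **Over-reaction:** double bromination or oxidation of the naphthol may also intervene.

The fallback puts oxygen instead of halogen at C4 and relies on the peri hydrogen bond rather than on ortho/para selectivity. It sets out from 2.
- Teuber oxidation with (KSO3)2NO (KH2PO4 buffer, acetone/H2O) gives 5-methoxynaphthalene-1,4-dione F5.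
- Na2S2O4 (Et2O/H2O, argon) reduces F5 to 5-methoxynaphthalene-1,4-diol F6.
- PhNTf2 (1 equiv) with Et3N should sulfonylate the free hydroxyl at C1 rather than the C4 hydroxyl, which is hydrogen-bonded to and shielded by the peri methoxy group. This gives 4-hydroxy-5-methoxynaphthalen-1-yl trifluoromethanesulfonate F7.
- TIPSOTf with 2,6-lutidine then gives 5-methoxy-4-(triisopropylsilyloxy)naphthalen-1-yl trifluoromethanesulfonate F8.
- F8 takes the place of 4 in the Negishi coupling with 8 under the conditions of step 6, and the route is rejoined at 9.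

Step 10.
- **Loss of the C1 oxygen:** slow departure of the tert-butyl group may give the silyl triflate time to ionise the benzylic C1–O bond. Elimination towards the ring A-conjugated unsaturated ester may also set in.

The fallback cleaves the ester at its alkyl side by π-allyl chemistry under neutral conditions. It sets out from 11.
- The cycloaddition of step 9 is run with commercial allyl acrylate in place of 12. This gives allyl (1S,2S,4S)-1-hydroxy-5-methoxy-4-[5-methoxy-4-(triisopropylsilyloxy)naphthalen-1-yl]-1,2,3,4-tetrahydronaphthalene-2-carboxylate F9.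
- TBSOTf (1.1 equiv) with 2,6-lutidine at −78 °C silylates only the hydroxyl and gives allyl (1S,2S,4S)-1-(tert-butyldimethylsilyloxy)-5-methoxy-4-[5-methoxy-4-(triisopropylsilyloxy)naphthalen-1-yl]-1,2,3,4-tetrahydronaphthalene-2-carboxylate F10.
- Pd(PPh3)4 (cat.) with morpholine in THF at 25 °C transfers the allyl group to the amine, and the route is rejoined at acid 16.

Further compounds
F1 | step 9 | tert-butyl 5-methoxy-4-[5-methoxy-4-(triisopropylsilyloxy)naphthalen-1-yl]-1-oxo-1,2,3,4-tetrahydronaphthalene-2-carboxylate (racemic) | COc1cccc2c1C(c1ccc(O[Si](C(C)C)(C(C)C)C(C)C)c3c(OC)cccc13)CC(C(=O)OC(C)(C)C)C2=O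
F2 | step 9 | 5-methoxy-4-[5-methoxy-4-(triisopropylsilyloxy)naphthalen-1-yl]-3,4-dihydronaphthalen-1(2H)-one (racemic) | COc1cccc2c1C(c1ccc(O[Si](C(C)C)(C(C)C)C(C)C)c3c(OC)cccc13)CCC2=O
F3 | step 9 | (1S,4S)-5-methoxy-4-[5-methoxy-4-(triisopropylsilyloxy)naphthalen-1-yl]-1,2,3,4-tetrahydronaphthalen-1-ol | COc1cccc2c1[C@H](c1ccc(O[Si](C(C)C)(C(C)C)C(C)C)c3c(OC)cccc13)CC[C@@H]2O
F4 | step 9 | (1S,4R)-5-methoxy-4-[5-methoxy-4-(triisopropylsilyloxy)naphthalen-1-yl]-1,2,3,4-tetrahydronaphthalen-1-ol | COc1cccc2c1[C@@H](c1ccc(O[Si](C(C)C)(C(C)C)C(C)C)c3c(OC)cccc13)CC[C@@H]2O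
F5 | step 2 | 5-methoxynaphthalene-1,4-dione | COc1cccc2c1C(=O)C=CC2=O
F6 | step 2 | 5-methoxynaphthalene-1,4-diol | COc1cccc2c(O)ccc(O)c12
F7 | step 2 | 4-hydroxy-5-methoxynaphthalen-1-yl trifluoromethanesulfonate | COc1cccc2c(OS(=O)(=O)C(F)(F)F)ccc(O)c12
F8 | step 2 | 5-methoxy-4-(triisopropylsilyloxy)naphthalen-1-yl trifluoromethanesulfonate | COc1cccc2c(OS(=O)(=O)C(F)(F)F)ccc(O[Si](C(C)C)(C(C)C)C(C)C)c12
F9 | step 10 | allyl (1S,2S,4S)-1-hydroxy-5-methoxy-4-[5-methoxy-4-(triisopropylsilyloxy)naphthalen-1-yl]-1,2,3,4-tetrahydronaphthalene-2-carboxylate | COc1cccc2c1[C@H](c1ccc(O[Si](C(C)C)(C(C)C)C(C)C)c3c(OC)cccc13)C[C@H](C(=O)OCC=C)[C@@H]2O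
F10 | step 10 | allyl (1S,2S,4S)-1-(tert-butyldimethylsilyloxy)-5-methoxy-4-[5-methoxy-4-(triisopropylsilyloxy)naphthalen-1-yl]-1,2,3,4-tetrahydronaphthalene-2-carboxylate | COc1cccc2c1[C@H](c1ccc(O[Si](C(C)C)(C(C)C)C(C)C)c3c(OC)cccc13)C[C@H](C(=O)OCC=C)[C@@H]2O[Si](C)(C)C(C)(C)C
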